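**Strategy.** Everything rests on cutting the aryl ether bond O1–C8a of ring C. Because O1 joins the benzylic stereocentre C2 to the ring A carbon C8a, a C2 carbinol of fixed (S) configuration can be arylated by the neighbouring C8a bromide without any bond to C2 being broken. In one operation the copper-catalysed O-arylation closes the six-membered ring C and carries the reagent-set configuration into the chroman with retention. Its precursor is an open 1,3-dioxygenated diarylpropane: free (S)-carbinol at C2, C4 oxygen masked as a triisopropylsilyl ether, ring A carrying Br at C8a, prenyl groups at C6 and C8 and a MOM ether at C7; ring B carries a 4'-MOM ether.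

Key step: step 8

Remarks on the chemistry:
- Flavanone numbering (O1, C2–C4, C4a, C5–C8, C8a; ring B primed) is used for all intermediates.
- Compounds 11 and 12 are racemic at C4, and 13–15 are pairs of C4 epimers with uniform (S) configuration at C2. This is assumed to be immaterial, because C4 becomes the carbonyl carbon in step 10.
- The C4 oxygen is carried as a TIPS ether, the common silyl group least prone to 1,3 O-to-O migration under carbonate at 110 °C.
- The ketone reduction uses catecholborane and not a BH3 complex, so that the two trisubstituted prenyl alkenes are not hydroborated.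

**Step 1**
Reactants: 1 2-bromo-4-hydroxybenzaldehyde
Product: 3 2-bromo-4-hydroxy-3,5-diiodobenzaldehyde, via 2-bromo-4-hydroxy-5-iodobenzaldehyde 2 (not isolated)
Conditions: NIS (2.3 equiv), TsOH·H2O (cat.), MeCN, rt to 40 °C
Reagents that add atoms: N-iodosuccinimide, O=C1CCC(=O)N1I
Why: Electrophilic aromatic iodination, in which the phenol directs to its two ortho carbons (para is blocked by the formyl group, itself meta-directing to the same carbons), so the open C5 position should be iodinated first and the position next to bromine second.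

**Step 2**
Reactants: 3 2-bromo-4-hydroxy-3,5-diiodobenzaldehyde
Product: 4 2-bromo-3,5-diiodo-4-(methoxymethoxy)benzaldehyde
Conditions: MOMCl, K2CO3, DMF, 0 °C to rt
Reagents that add atoms: chloromethyl methyl ether, COCCl
Why: Williamson-type O-alkylation of the acidic diiodophenoxide by the highly electrophilic alpha-chloro ether should give the MOM acetal, which masks the phenol for the organometallic and basic steps that follow.

**Step 3**
Reactants: 4 2-bromo-3,5-diiodo-4-(methoxymethoxy)benzaldehyde; 5 tributyl(3-methylbut-2-enyl)stannane (2.4 equiv)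
Product: 7 2-bromo-4-(methoxymethoxy)-3,5-bis(3-methylbut-2-en-1-yl)benzaldehyde, via 2-bromo-3-iodo-4-(methoxymethoxy)-5-(3-methylbut-2-en-1-yl)benzaldehyde 6 (not isolated)
Conditions: Pd2(dba)3 (5 mol%), AsPh3 (20 mol%), DMF, 60 °C
Reagents that add atoms: none
Why: Migita–Kosugi–Stille coupling, in which zerovalent palladium adds to the two C–I bonds far faster than to C–Br, the allylic stannane transmetalates readily even at the flanked iodide, and reductive elimination at the primary allyl terminus should give the linear prenyl groups while the bromide needed in step 8 is kept.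

**Step 4**
Reactants: 8 4'-hydroxyacetophenone
Product: 9 4'-(methoxymethoxy)acetophenone
Conditions: MOMCl, K2CO3, acetone, rt
Reagents that add atoms: chloromethyl methyl ether, COCCl
Why: Williamson-type O-alkylation of the phenoxide should give the MOM ether, so that the ketone can be enolised without a competing phenoxide.

**Step 5**
Reactants: 9 4'-(methoxymethoxy)acetophenone; 7 2-bromo-4-(methoxymethoxy)-3,5-bis(3-methylbut-2-en-1-yl)benzaldehyde
Product: 11 rac-3-[2-bromo-4-(methoxymethoxy)-3,5-bis(3-methylbut-2-en-1-yl)phenyl]-3-hydroxy-1-[4-(methoxymethoxy)phenyl]propan-1-one, via lithium 1-[4-(methoxymethoxy)phenyl]ethenolate 10 (not isolated)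
Conditions: LiN(i-Pr)2, THF, −78 °C; then 7, −78 °C; aq. NH4Cl at −78 °C
Reagents that add atoms: none
Why: Directed aldol addition of the preformed lithium enolate to the non-enolisable aldehyde should form the C3–C4 bond, the cold quench avoiding retro-aldol cleavage and dehydration; the new C4 carbinol is racemic, which does not matter.

**Step 6**
Reactants: 11 rac-aldol adduct
Product: 12 rac-3-[2-bromo-4-(methoxymethoxy)-3,5-bis(3-methylbut-2-en-1-yl)phenyl]-1-[4-(methoxymethoxy)phenyl]-3-(triisopropylsilyloxy)propan-1-one
Conditions: i-Pr3SiOTf, 2,6-lutidine, CH2Cl2, −78 to 0 °C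
Reagents that add atoms: triisopropylsilyl trifluoromethanesulfonate, CC(C)[Si](OS(=O)(=O)C(F)(F)F)(C(C)C)C(C)C
Why: Silylation of the secondary benzylic alcohol with a silyl triflate and a hindered pyridine base is fast at low temperature, should leave the aryl MOM acetals alone, and blocks the beta-hydroxy ketone against retro-aldol, elimination and hydroxyl-directed reduction.

**Step 7**
Reactants: 12 rac-silyloxy ketone
Product: 13 (1S)-3-[2-bromo-4-(methoxymethoxy)-3,5-bis(3-methylbut-2-en-1-yl)phenyl]-1-[4-(methoxymethoxy)phenyl]-3-(triisopropylsilyloxy)propan-1-ol (both C3 epimers)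
Conditions: (R)-2-methyl-CBS-oxazaborolidine (20 mol%), catecholborane, toluene, −78 to −40 °C; then MeOH, 1 M aq. NaOH wash
Reagents that add atoms: none
Why: Corey–Bakshi–Shibata reduction, in which the (R)-oxazaborolidine binds the ketone with the aryl group as the large substituent and should deliver hydride to the face that gives the (S)-benzylic carbinol (the sense established for aryl alkyl ketones) under reagent control for both enantiomers of 12, while catecholborane at low temperature leaves the prenyl alkenes untouched.

**Step 8**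
Reactants: 13 (1S)-bromo carbinol (both C3 epimers)
Product: 14 (2S)-7-(methoxymethoxy)-2-[4-(methoxymethoxy)phenyl]-6,8-bis(3-methylbut-2-en-1-yl)-4-(triisopropylsilyloxy)chromane (both C4 epimers)
Conditions: CuI (20 mol%), 3,4,7,8-tetramethyl-1,10-phenanthroline (40 mol%), Cs2CO3 (2 equiv), toluene, 110 °C, Ar
Reagents that add atoms: none
Why: Cs2CO3 deprotonates the only free hydroxyl, the alkoxide binds phenanthroline-ligated monovalent copper, the C8a–Br bond adds oxidatively to give a seven-membered aryl(alkoxy) trivalent copper chelate, and C–O reductive elimination releases the chroman and returns monovalent copper. The closest known reaction type is the Ullmann-type copper-catalysed O-arylation of aliphatic alcohols with aryl halides in its intramolecular, chroman-forming variant. Ring C is closed in a formal 6-exo mode at the sp2 carbon C8a by the tethered oxygen, the metallacycle contracting to the six-membered ring on reductive elimination. No stereocentre is created: C2 keeps its (S) configuration because the C2–O bond is never broken, and both C4 epimers should cyclise. The step needs chemoselectivity for O-arylation over hydrodebromination and carbinol oxidation, which is secured because copper alkoxides are reluctant to undergo beta-hydride elimination, the C4 oxygen is capped by a migration-resistant TIPS group (and could only form a four-membered ring), and C8a–Br is the only carbon–halogen bond. The second ortho substituent, the C8 prenyl group, should be tolerated because the nucleophile is delivered intramolecularly.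

**Step 9**
Reactants: 14 (2S)-flavan-4-ol TIPS ether (both C4 epimers)
Product: 15 (2S)-7-(methoxymethoxy)-2-[4-(methoxymethoxy)phenyl]-6,8-bis(3-methylbut-2-en-1-yl)chroman-4-ol (both C4 epimers)
Conditions: Bu4NF, THF, rt
Reagents that add atoms: none
Why: Fluoride-mediated desilylation, driven by the strong Si–F bond, should free the C4 alcohol while MOM ethers, the aryl ether and the prenyl groups are inert.

**Step 10**
Reactants: 15 (2S)-flavan-4-ol (both C4 epimers)
Product: 16 (2S)-7-(methoxymethoxy)-2-[4-(methoxymethoxy)phenyl]-6,8-bis(3-methylbut-2-en-1-yl)chroman-4-one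
Conditions: Dess–Martin periodinane, NaHCO3, CH2Cl2, 0 °C to rt
Reagents that add atoms: none
Why: Dess–Martin oxidation should convert both C4 epimers into one ketone under buffered conditions; C2 is not alpha to the carbonyl and both phenols are still capped, so ring opening to a chalcone is not available.

**Step 11**
Reactants: 16 (2S)-bis-MOM flavanone
Product: 19 (2S)-7-hydroxy-2-(4-hydroxyphenyl)-6,8-bis(3-methylbut-2-en-1-yl)chroman-4-one, via 7-hydroxy-4'-O-MOM flavanone 17 (not isolated), via 4'-hydroxy-7-O-MOM flavanone 18 (not isolated)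
Conditions: 2 M aq. HCl, MeOH, rt to 40 °C
Reagents that add atoms: none
Why: Acid-catalysed acetal exchange with methanol should cleave both aryl MOM ethers in either order; dilute acid at moderate temperature is chosen so that the prenyl alkenes are not protonated and the flavanone, which racemises through base-induced ring opening, keeps its (2S) configuration.

**Compound list**

1 | 2-bromo-4-hydroxybenzaldehyde | O=Cc1ccc(O)cc1Br | starting material
2 | 2-bromo-4-hydroxy-5-iodobenzaldehyde | O=Cc1cc(I)c(O)cc1Br | intermediate (not isolated)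
3 | 2-bromo-4-hydroxy-3,5-diiodobenzaldehyde | O=Cc1cc(I)c(O)c(I)c1Br | intermediate
4 | 2-bromo-3,5-diiodo-4-(methoxymethoxy)benzaldehyde | O=Cc1cc(I)c(OCOC)c(I)c1Br | intermediate
5 | tributyl(3-methylbut-2-enyl)stannane | CC(C)=CC[Sn](CCCC)(CCCC)CCCC | starting material
6 | 2-bromo-3-iodo-4-(methoxymethoxy)-5-(3-methylbut-2-en-1-yl)benzaldehyde | O=Cc1cc(CC=C(C)C)c(OCOC)c(I)c1Br | intermediate (not isolated)
7 | 2-bromo-4-(methoxymethoxy)-3,5-bis(3-methylbut-2-en-1-yl)benzaldehyde | O=Cc1cc(CC=C(C)C)c(OCOC)c(CC=C(C)C)c1Br | intermediate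
8 | 4'-hydroxyacetophenone | CC(=O)c1ccc(O)cc1 | starting material
9 | 4'-(methoxymethoxy)acetophenone | CC(=O)c1ccc(OCOC)cc1 | intermediate
10 | lithium 1-[4-(methoxymethoxy)phenyl]ethenolate | [Li]OC(=C)c1ccc(OCOC)cc1 | intermediate (not isolated)
11 | rac-3-[2-bromo-4-(methoxymethoxy)-3,5-bis(3-methylbut-2-en-1-yl)phenyl]-3-hydroxy-1-[4-(methoxymethoxy)phenyl]propan-1-one | CC(C)=CCc1cc(C(O)CC(=O)c2ccc(OCOC)cc2)c(Br)c(CC=C(C)C)c1OCOC | intermediate
12 | rac-3-[2-bromo-4-(methoxymethoxy)-3,5-bis(3-methylbut-2-en-1-yl)phenyl]-1-[4-(methoxymethoxy)phenyl]-3-(triisopropylsilyloxy)propan-1-one | CC(C)=CCc1cc(C(O[Si](C(C)C)(C(C)C)C(C)C)CC(=O)c2ccc(OCOC)cc2)c(Br)c(CC=C(C)C)c1OCOC | intermediate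
13 | (1S)-3-[2-bromo-4-(methoxymethoxy)-3,5-bis(3-methylbut-2-en-1-yl)phenyl]-1-[4-(methoxymethoxy)phenyl]-3-(triisopropylsilyloxy)propan-1-ol, both C3 epimers (precursor of the key step) | CC(C)=CCc1cc(C(O[Si](C(C)C)(C(C)C)C(C)C)C[C@H](O)c2ccc(OCOC)cc2)c(Br)c(CC=C(C)C)c1OCOC | intermediate
14 | (2S)-7-(methoxymethoxy)-2-[4-(methoxymethoxy)phenyl]-6,8-bis(3-methylbut-2-en-1-yl)-4-(triisopropylsilyloxy)chromane, both C4 epimers (product of the key step) | CC(C)=CCc1cc2c(c(CC=C(C)C)c1OCOC)O[C@H](c1ccc(OCOC)cc1)CC2O[Si](C(C)C)(C(C)C)C(C)C | intermediate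
15 | (2S)-7-(methoxymethoxy)-2-[4-(methoxymethoxy)phenyl]-6,8-bis(3-methylbut-2-en-1-yl)chroman-4-ol, both C4 epimers | CC(C)=CCc1cc2c(c(CC=C(C)C)c1OCOC)O[C@H](c1ccc(OCOC)cc1)CC2O | intermediate
16 | (2S)-7-(methoxymethoxy)-2-[4-(methoxymethoxy)phenyl]-6,8-bis(3-methylbut-2-en-1-yl)chroman-4-one | CC(C)=CCc1cc2c(c(CC=C(C)C)c1OCOC)O[C@H](c1ccc(OCOC)cc1)CC2=O | intermediate
17 | (2S)-7-hydroxy-2-[4-(methoxymethoxy)phenyl]-6,8-bis(3-methylbut-2-en-1-yl)chroman-4-one | CC(C)=CCc1cc2c(c(CC=C(C)C)c1O)O[C@H](c1ccc(OCOC)cc1)CC2=O | intermediate (not isolated)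
18 | (2S)-2-(4-hydroxyphenyl)-7-(methoxymethoxy)-6,8-bis(3-methylbut-2-en-1-yl)chroman-4-one | CC(C)=CCc1cc2c(c(CC=C(C)C)c1OCOC)O[C@H](c1ccc(O)cc1)CC2=O | intermediate (not isolated)
19 | (2S)-7-hydroxy-2-(4-hydroxyphenyl)-6,8-bis(3-methylbut-2-en-1-yl)chroman-4-one | CC(C)=CCc1cc2c(c(CC=C(C)C)c1O)O[C@H](c1ccc(O)cc1)CC2=O | target

**Totals and risks**

Total step count: 11. Longest linear sequence: 10 steps (steps 1–3 and 5–11, from compound 1); step 4 is a one-step side branch.

The three steps most likely to fail:

1. Step 8 (ring closure). Oxidative addition at the electron-rich, doubly ortho-substituted C8a–Br bond may be slow, so that hydrodebromination or slow oxidation of the benzylic alkoxide overtakes C–O bond formation. The fallback closes ring C at O1–C2 by invertive displacement instead of at O1–C8a. It sets out from ketone 12. Miyaura borylation (B2pin2, Pd(OAc)2, SPhos, KOAc, dioxane, 90 °C) should give the aryl pinacol boronate F1. Oxidation with NaBO3·4H2O in THF–H2O at rt should give the phenol ketone F2. Asymmetric transfer hydrogenation with the opposite-sense catalyst RuCl[(R,R)-TsDPEN](p-cymene) in HCO2H–Et3N should give the (1R)-carbinol phenol F3. Mitsunobu cyclisation (PPh3, DIAD, toluene, 0 °C) should then displace the activated (R)-carbinol by the C8a phenol with inversion, giving (S) at C2 and coming back to the route at 14. Low temperature is needed because ionisation of the 4-alkoxybenzylic oxyphosphonium would erode the configuration.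

2. Step 3 (double Stille coupling). Halogen discrimination may be lost once only the flanked iodide remains (oxidative addition at the aldehyde-activated C–Br bond), coupling at the iodide between Br and OMOM may stall, or the prenyl group may be transferred through its tertiary terminus. The fallback uses no aryl–palladium chemistry; the side chains arrive by Claisen rearrangement and are converted to prenyl by cross-metathesis. It sets out from 1. O-Allylation (allyl bromide, K2CO3, acetone) should give 4-(allyloxy)-2-bromobenzaldehyde F4. Heating (N,N-diethylaniline, 190 °C) should give the two ortho-allyl phenols 3-allyl-2-bromo-4-hydroxybenzaldehyde F5 and 5-allyl-2-bromo-4-hydroxybenzaldehyde F6, which are carried on together. A second O-allylation should give 3-allyl-4-(allyloxy)-2-bromobenzaldehyde F7 and 5-allyl-4-(allyloxy)-2-bromobenzaldehyde F8. A second Claisen rearrangement should converge both on 3,5-diallyl-2-bromo-4-hydroxybenzaldehyde F9. MOM protection (MOMCl, K2CO3, DMF) should give 3,5-diallyl-2-bromo-4-(methoxymethoxy)benzaldehyde F10. Double cross-metathesis with excess 2-methyl-2-butene (second-generation Grubbs catalyst RuCl2(=CHPh)(H2IMes)(PCy3), CH2Cl2, 40 °C) should come back to the route at 7.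

3. Step 7 (reduction that sets C2). Facial selectivity may be poor if the bulky beta-silyloxy side chain rivals the aryl group in effective size at the oxazaborolidine, or if slow catalysed reduction lets uncatalysed background reduction compete. The fallback moves the source of facial control from steric size to a CH–π contact between catalyst arene and ketone aryl group, and uses no boron hydride. It sets out from 12. Asymmetric transfer hydrogenation with RuCl[(S,S)-TsDPEN](p-cymene) in HCO2H–Et3N (5:2) with EtOAc as co-solvent at 40 °C should give the (S)-carbinol and come back to the route at 13; no new compound is made.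

**Further compounds**

F1 | step 8 | rac-3-[4-(methoxymethoxy)-3,5-bis(3-methylbut-2-en-1-yl)-2-(4,4,5,5-tetramethyl-1,3,2-dioxaborolan-2-yl)phenyl]-1-[4-(methoxymethoxy)phenyl]-3-(triisopropylsilyloxy)propan-1-one | CC(C)=CCc1cc(C(O[Si](C(C)C)(C(C)C)C(C)C)CC(=O)c2ccc(OCOC)cc2)c(B2OC(C)(C)C(C)(C)O2)c(CC=C(C)C)c1OCOC
F2 | step 8 | rac-3-[2-hydroxy-4-(methoxymethoxy)-3,5-bis(3-methylbut-2-en-1-yl)phenyl]-1-[4-(methoxymethoxy)phenyl]-3-(triisopropylsilyloxy)propan-1-one | CC(C)=CCc1cc(C(O[Si](C(C)C)(C(C)C)C(C)C)CC(=O)c2ccc(OCOC)cc2)c(O)c(CC=C(C)C)c1OCOC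
F3 | step 8 | (1R)-3-[2-hydroxy-4-(methoxymethoxy)-3,5-bis(3-methylbut-2-en-1-yl)phenyl]-1-[4-(methoxymethoxy)phenyl]-3-(triisopropylsilyloxy)propan-1-ol, both C3 epimers | CC(C)=CCc1cc(C(O[Si](C(C)C)(C(C)C)C(C)C)C[C@@H](O)c2ccc(OCOC)cc2)c(O)c(CC=C(C)C)c1OCOC
F4 | step 3 | 4-(allyloxy)-2-bromobenzaldehyde | O=Cc1ccc(OCC=C)cc1Br
F5 | step 3 | 3-allyl-2-bromo-4-hydroxybenzaldehyde | O=Cc1ccc(O)c(CC=C)c1Br
F6 | step 3 | 5-allyl-2-bromo-4-hydroxybenzaldehyde | O=Cc1cc(CC=C)c(O)cc1Br
F7 | step 3 | 3-allyl-4-(allyloxy)-2-bromobenzaldehyde | O=Cc1ccc(OCC=C)c(CC=C)c1Br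
F8 | step 3 | 5-allyl-4-(allyloxy)-2-bromobenzaldehyde | O=Cc1cc(CC=C)c(OCC=C)cc1Br
F9 | step 3 | 3,5-diallyl-2-bromo-4-hydroxybenzaldehyde | O=Cc1cc(CC=C)c(O)c(CC=C)c1Br
F10 | step 3 | 3,5-diallyl-2-bromo-4-(methoxymethoxy)benzaldehyde | O=Cc1cc(CC=C)c(OCOC)c(CC=C)c1Br
F0 | step 7 | none | none
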